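**Retrosynthetic overview**
1. Target ⇒ peri-selective 5-O-demethylation, O-debenzylation and 3-O-methylation of a flavonol ⇒ C3 oxidation of 3',5'-bis(benzyloxy)-5,6,7,8,4'-pentamethoxyflavone.
2. Ring C is the only ring built and is closed last, by oxidative oxa-Michael cyclisation (O1–C2) of a 2'-hydroxychalcone. Rings A and B come from benzenoid starting materials.
3. Key C–C bond: C2–C3 of the flavone (the chalcone Cα=Cβ), made by an intermolecular Claisen–Schmidt aldol condensation of fragment A (2-hydroxy-3,4,5,6-tetramethoxyacetophenone) and fragment B (3,5-bis(benzyloxy)-4-methoxybenzaldehyde).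
4. Fragment A ⇒ pentamethoxybenzene (Friedel–Crafts acylation with ortho-demethylation) ⇒ 3,4,5-trimethoxyphenol (methylation, Vilsmeier formylation, Baeyer–Villiger oxidation, methylation).
5. Fragment B ⇒ methyl gallate (4-O-methylation, 3,5-di-O-benzylation, ester to aldehyde).

Assumption: the target SMILES carries no stereocentre, stereogenic axis or stereogenic double bond. It is therefore one achiral compound and no enantioselective step is needed. Racemic centres occur only in the transient compounds 15, 17 and 19 and are erased.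

**Fragment A**

Step 1
Reactants: 1 3,4,5-trimethoxyphenol
Product: 2 1,2,3,5-tetramethoxybenzene
Conditions: MeI (1.5 equiv), K2CO3 (2 equiv), acetone, reflux, 8 h
Reagents that add atoms: iodomethane CI
Why: Williamson ether synthesis, in which the phenoxide of 1 attacks MeI by SN2 and no other nucleophilic site is present.

Step 2
Reactants: 2 1,2,3,5-tetramethoxybenzene
Product: 4 2,3,4,6-tetramethoxybenzaldehyde, via aryliminium chloride 3 (not isolated)
Conditions: POCl3 (1.5 equiv), DMF, 0 °C to 60 °C, 3 h; then ice–water, 2 h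
Reagents that add atoms: N,N-dimethylformamide CN(C)C=O; water O
Why: Vilsmeier–Haack formylation, where the two free positions of 2 are equivalent by symmetry and each is ortho, ortho and para to methoxy groups, so one iminium salt 3 forms and water hydrolyses it to 4.

Step 3
Reactants: 4 2,3,4,6-tetramethoxybenzaldehyde
Product: 6 2,3,4,6-tetramethoxyphenol, via aryl formate 5 (not isolated)
Conditions: mCPBA (1.2 equiv), CH2Cl2, 0 °C to rt; aqueous wash; then MeOH, cat. HCl, rt, N2
Reagents that add atoms: 3-chloroperbenzoic acid O=C(OO)c1cccc(Cl)c1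
Why: Baeyer–Villiger oxidation (Dakin-type outcome), in which the electron-rich aryl group migrates in preference to hydride to give formate 5, and acid-catalysed methanolysis frees the phenol without exposing an air-sensitive phenoxide.

Step 4
Reactants: 6 2,3,4,6-tetramethoxyphenol
Product: 7 pentamethoxybenzene
Conditions: MeI (1.5 equiv), K2CO3 (2 equiv), DMF, rt, 12 h
Reagents that add atoms: iodomethane CI
Why: Williamson ether synthesis on the single phenol, which proceeds despite two ortho methoxy groups because MeI is small.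

Step 5
Reactants: 7 pentamethoxybenzene
Product: 9 1-(2-hydroxy-3,4,5,6-tetramethoxyphenyl)ethanone, via pentamethoxyacetophenone 8 (not isolated)
Conditions: AcCl (2 equiv), AlCl3 (3 equiv), Et2O, 0 °C to rt, 24 h; then ice / 2 M HCl
Reagents that add atoms: acetyl chloride CC(Cl)=O
Why: Friedel–Crafts acylation at the only ring C–H gives 8, in which AlCl3 held between the new C=O and one of the two equivalent ortho OMe groups lets chloride remove just that methyl group (chelation-directed ether cleavage), and the chelated phenoxide then shields the second ortho OMe under these mild conditions.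

**Fragment B**

Step 6
Reactants: 10 methyl gallate (methyl 3,4,5-trihydroxybenzoate)
Product: 11 methyl 3,5-dihydroxy-4-methoxybenzoate
Conditions: MeI (1.05 equiv), NaHCO3 (1.5 equiv), DMF, 40 °C, 24 h
Reagents that add atoms: iodomethane CI
Why: Regioselective Williamson methylation, since the 4-OH para to the ester is the most acidic phenol and the only one NaHCO3 ionises appreciably, so near-stoichiometric MeI gives mainly the 4-O-methyl ether, which is purified by crystallisation or chromatography.

Step 7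
Reactants: 11 methyl 3,5-dihydroxy-4-methoxybenzoate
Product: 12 methyl 3,5-bis(benzyloxy)-4-methoxybenzoate
Conditions: BnBr (2.4 equiv), K2CO3 (3 equiv), DMF, 60 °C, 6 h
Reagents that add atoms: benzyl bromide BrCc1ccccc1
Why: Exhaustive Williamson benzylation of the two remaining equivalent phenols, giving ethers that withstand base, I2/DMSO and DMDO and leave by hydrogenolysis.

Step 8
Reactants: 12 methyl 3,5-bis(benzyloxy)-4-methoxybenzoate
Product: 13 [3,5-bis(benzyloxy)-4-methoxyphenyl]methanol
Conditions: LiAlH4 (1.2 equiv), THF, 0 °C to rt, 2 h; then H2O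
Reagents that add atoms: none
Why: Hydride reduction of the ester to the primary alcohol, with aryl benzyl and methyl ethers inert to LiAlH4.

Step 9
Reactants: 13 [3,5-bis(benzyloxy)-4-methoxyphenyl]methanol
Product: 14 3,5-bis(benzyloxy)-4-methoxybenzaldehyde
Conditions: activated MnO2 (10 equiv), CH2Cl2, rt, 12 h
Reagents that add atoms: none
Why: Heterogeneous MnO2 oxidation is selective for benzylic alcohols and stops cleanly at the aldehyde.

**Union of the fragments and end-game**

Step 10
Reactants: 9 1-(2-hydroxy-3,4,5,6-tetramethoxyphenyl)ethanone; 14 3,5-bis(benzyloxy)-4-methoxybenzaldehyde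
Product: 16 (E)-3-[3,5-bis(benzyloxy)-4-methoxyphenyl]-1-(2-hydroxy-3,4,5,6-tetramethoxyphenyl)prop-2-en-1-one, via aldol adduct 15 (not isolated)
Conditions: KOH (50% aq, 10 equiv), EtOH–THF 3:1, rt, 48 h; then 2 M HCl to pH 3
Reagents that add atoms: none
Why: Claisen–Schmidt crossed aldol condensation, in which only 9 can enolise and only 14 is an aldehyde, so the enolate of 9 adds to 14 to form the future C2–C3 bond, and E1cB loss of water from racemic 15 erases its carbinol centre and gives the conjugated E-alkene under thermodynamic control.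

Step 11
Reactants: 16 (E)-chalcone
Product: 18 2-[3,5-bis(benzyloxy)-4-methoxyphenyl]-5,6,7,8-tetramethoxy-4H-chromen-4-one, via flavanone 17 (not isolated)
Conditions: I2 (10 mol%), DMSO, 130 °C, 3 h
Reagents that add atoms: none
Why: Oxa-Michael closure of the 2'-OH onto the enone gives racemic flavanone 17, and iodine-mediated dehydrogenation with DMSO as terminal oxidant removes its stereocentre and makes ring C a 4-pyrone, so any flavanone already present in crude 16 converges on 18.

Step 12
Reactants: 18 3',5'-bis(benzyloxy)-5,6,7,8,4'-pentamethoxyflavone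
Product: 20 2-[3,5-bis(benzyloxy)-4-methoxyphenyl]-3-hydroxy-5,6,7,8-tetramethoxy-4H-chromen-4-one, via flavone epoxide 19 (not isolated)
Conditions: DMDO (ca. 0.08 M in acetone, 3 equiv in portions), CH2Cl2, 0 °C to rt, 16 h; then p-TsOH·H2O (10 mol%), CH2Cl2, rt, 1 h
Reagents that add atoms: dimethyldioxirane CC1(C)OO1
Why: Electrophilic epoxidation of the enol-ether C2=C3 bond gives racemic epoxide 19, whose acid-catalysed opening at C2 (aryl-stabilised oxocarbenium ion) and loss of H-3 restores the pyrone as the flavonol, which avoids the Algar–Flynn–Oyamada reaction that diverts 6'-alkoxychalcones to aurones.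

Step 13
Reactants: 20 3-hydroxyflavone
Product: 21 2-[3,5-bis(benzyloxy)-4-methoxyphenyl]-3,5,6,7,8-pentamethoxy-4H-chromen-4-one
Conditions: MeI (2 equiv), K2CO3 (2 equiv), acetone, reflux, 6 h
Reagents that add atoms: iodomethane CI
Why: Williamson methylation of the only free hydroxyl group, the acidic enolic 3-OH.

Step 14
Reactants: 21 3',5'-bis(benzyloxy)-3,5,6,7,8,4'-hexamethoxyflavone
Product: 22 2-(3,5-dihydroxy-4-methoxyphenyl)-3,5,6,7,8-pentamethoxy-4H-chromen-4-one
Conditions: H2 (1 atm), 10% Pd/C, EtOAc–MeOH 1:1, rt, 4 h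
Reagents that add atoms: none
Why: Catalytic hydrogenolysis cleaves both benzylic C–O bonds, while the tetrasubstituted pyrone C=C and the aryl methyl ethers are inert at 1 atm.

Step 15
Reactants: 22 3',5'-dihydroxy-3,5,6,7,8,4'-hexamethoxyflavone
Product: 23 5,3',5'-trihydroxy-3,6,7,8,4'-pentamethoxyflavone
Conditions: 3 M HCl in EtOH–H2O (conc. HCl/EtOH 1:3), reflux, N2, 24–48 h (HPLC control)
Reagents that add atoms: none
Why: Peri-selective acid cleavage of an aryl methyl ether, in which protonation of the pyrone C=O activates the crowded 5-OMe, chloride takes its methyl group by SN2 and the new 5-OH is locked in a six-membered hydrogen bond, whereas 3-OMe would gain only a weaker five-membered one, the other OMe groups are ordinary aryl ethers inert to 3 M HCl, and any Wessely–Moser ring opening is degenerate because ring A is symmetric.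

**Compound list**
1 | 3,4,5-trimethoxyphenol | COc1cc(O)cc(OC)c1OC | starting material
2 | 1,2,3,5-tetramethoxybenzene | COc1cc(OC)c(OC)c(OC)c1 | intermediate
3 | N,N-dimethyl(2,3,4,6-tetramethoxybenzylidene)iminium chloride (not isolated) | C[N+](C)=Cc1c(OC)cc(OC)c(OC)c1OC.[Cl-] | intermediate
4 | 2,3,4,6-tetramethoxybenzaldehyde | COc1cc(OC)c(C=O)c(OC)c1OC | intermediate
5 | 2,3,4,6-tetramethoxyphenyl formate (not isolated) | COc1cc(OC)c(OC=O)c(OC)c1OC | intermediate
6 | 2,3,4,6-tetramethoxyphenol | COc1cc(OC)c(O)c(OC)c1OC | intermediate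
7 | pentamethoxybenzene | COc1cc(OC)c(OC)c(OC)c1OC | intermediate
8 | 1-(2,3,4,5,6-pentamethoxyphenyl)ethanone (not isolated) | CC(=O)c1c(OC)c(OC)c(OC)c(OC)c1OC | intermediate
9 | 1-(2-hydroxy-3,4,5,6-tetramethoxyphenyl)ethanone (fragment A) | CC(=O)c1c(O)c(OC)c(OC)c(OC)c1OC | intermediate
10 | methyl gallate | COC(=O)c1cc(O)c(O)c(O)c1 | starting material
11 | methyl 3,5-dihydroxy-4-methoxybenzoate | COC(=O)c1cc(O)c(OC)c(O)c1 | intermediate
12 | methyl 3,5-bis(benzyloxy)-4-methoxybenzoate | COC(=O)c1cc(OCc2ccccc2)c(OC)c(OCc2ccccc2)c1 | intermediate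
13 | [3,5-bis(benzyloxy)-4-methoxyphenyl]methanol | OCc1cc(OCc2ccccc2)c(OC)c(OCc2ccccc2)c1 | intermediate
14 | 3,5-bis(benzyloxy)-4-methoxybenzaldehyde (fragment B) | O=Cc1cc(OCc2ccccc2)c(OC)c(OCc2ccccc2)c1 | intermediate
15 | 3-[3,5-bis(benzyloxy)-4-methoxyphenyl]-3-hydroxy-1-(2-hydroxy-3,4,5,6-tetramethoxyphenyl)propan-1-one (racemic, not isolated) | COc1c(OCc2ccccc2)cc(C(O)CC(=O)c2c(O)c(OC)c(OC)c(OC)c2OC)cc1OCc1ccccc1 | intermediate
16 | (E)-3-[3,5-bis(benzyloxy)-4-methoxyphenyl]-1-(2-hydroxy-3,4,5,6-tetramethoxyphenyl)prop-2-en-1-one | COc1c(OCc2ccccc2)cc(/C=C/C(=O)c2c(O)c(OC)c(OC)c(OC)c2OC)cc1OCc1ccccc1 | intermediate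
17 | 2-[3,5-bis(benzyloxy)-4-methoxyphenyl]-5,6,7,8-tetramethoxychroman-4-one (racemic, not isolated) | COc1c(OCc2ccccc2)cc(C2CC(=O)c3c(OC)c(OC)c(OC)c(OC)c3O2)cc1OCc1ccccc1 | intermediate
18 | 2-[3,5-bis(benzyloxy)-4-methoxyphenyl]-5,6,7,8-tetramethoxy-4H-chromen-4-one | COc1c(OCc2ccccc2)cc(-c2cc(=O)c3c(OC)c(OC)c(OC)c(OC)c3o2)cc1OCc1ccccc1 | intermediate
19 | 2,3-epoxide of 18 (racemic, cis-fused by ring constraint, not isolated) | COc1c(OCc2ccccc2)cc(C23OC2C(=O)c2c(OC)c(OC)c(OC)c(OC)c2O3)cc1OCc1ccccc1 | intermediate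
20 | 2-[3,5-bis(benzyloxy)-4-methoxyphenyl]-3-hydroxy-5,6,7,8-tetramethoxy-4H-chromen-4-one | COc1c(OCc2ccccc2)cc(-c2oc3c(OC)c(OC)c(OC)c(OC)c3c(=O)c2O)cc1OCc1ccccc1 | intermediate
21 | 2-[3,5-bis(benzyloxy)-4-methoxyphenyl]-3,5,6,7,8-pentamethoxy-4H-chromen-4-one | COc1c(OCc2ccccc2)cc(-c2oc3c(OC)c(OC)c(OC)c(OC)c3c(=O)c2OC)cc1OCc1ccccc1 | intermediate
22 | 2-(3,5-dihydroxy-4-methoxyphenyl)-3,5,6,7,8-pentamethoxy-4H-chromen-4-one | COc1c(O)cc(-c2oc3c(OC)c(OC)c(OC)c(OC)c3c(=O)c2OC)cc1O | intermediate
23 | 5,3',5'-trihydroxy-3,6,7,8,4'-pentamethoxyflavone (achiral) | COc1c(O)cc(-c2oc3c(OC)c(OC)c(OC)c(O)c3c(=O)c2OC)cc1O | target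

**Totals**
Total step count: 15.
Longest linear sequence: 11 steps (steps 1–5 and 10–15, from 1). The branch from 10 is 4 steps before the union.

**Three steps most likely to fail**

Step 15 may stall, or may also touch the 3-OMe or 6-OMe group. The fallback sets out from 18 and comes back at 23. It replaces the late selective demethylation by a protecting-group swap made before C3 carries any oxygen.
- Flavone 18, whose carbonyl is flanked by a single methoxy group, is treated with AlCl3 in MeCN (60 °C, then dilute HCl). This gives 2-[3,5-bis(benzyloxy)-4-methoxyphenyl]-5-hydroxy-6,7,8-trimethoxy-4H-chromen-4-one F5.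
- The crude product is benzylated under forcing conditions (BnBr, K2CO3, KI, DMF, 80 °C). This caps the chelated 5-OH and repairs any ring B benzyl ether lost to the Lewis acid, giving 5-(benzyloxy)-2-[3,5-bis(benzyloxy)-4-methoxyphenyl]-6,7,8-trimethoxy-4H-chromen-4-one F6.
- DMDO converts F6 into the flavone 2,3-epoxide F7. Catalytic p-TsOH isomerises it to the 5,3',5'-tris(benzyloxy)-3-hydroxy-6,7,8,4'-tetramethoxyflavone F8.
- MeI/K2CO3 gives the 5,3',5'-tris(benzyloxy)-3,6,7,8,4'-pentamethoxyflavone F9.
- One global hydrogenolysis (H2, 10% Pd/C) delivers 23.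

Step 12 may suffer slow epoxidation of the pyrone, or competing oxidation of the benzyl ethers or electron-rich rings. The fallback sets out from 18 and comes back at 20. It swaps electrophilic oxidation for deprotonation, borylation and oxidation.
- LDA (THF, −78 °C) removes H-3, which is acidified and directed by the neighbouring carbonyl group, to give the 3-lithioflavone F3.
- B(OMe)3 traps it. After an AcOH quench this gives the dimethyl flavon-3-ylboronate F4.
- H2O2/AcOH in the same flask oxidises the C–B bond to the C–OH bond of 20.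

Step 6 may give mixtures of 3-O-, 4-O- and di-O-methyl ethers. The fallback sets out from 10 and comes back at 11. It differentiates the hydroxyl groups through their acetates.
- Ac2O/pyridine gives methyl 3,4,5-triacetoxybenzoate F1.
- Heating F1 with MeI and K2CO3 in acetone exchanges only the most labile acetate, the one para to the ester, for methyl. This gives methyl 3,5-diacetoxy-4-methoxybenzoate F2.
- Acid-catalysed methanolysis (cat. HCl, MeOH, reflux) removes the two remaining acetates to give 11.

**Further compounds**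
F1 | step 6 | methyl 3,4,5-triacetoxybenzoate | COC(=O)c1cc(OC(C)=O)c(OC(C)=O)c(OC(C)=O)c1
F2 | step 6 | methyl 3,5-diacetoxy-4-methoxybenzoate | COC(=O)c1cc(OC(C)=O)c(OC)c(OC(C)=O)c1
F3 | step 12 | 3-lithio derivative of flavone 18 | COc1c(OCc2ccccc2)cc(-c2oc3c(OC)c(OC)c(OC)c(OC)c3c(=O)c2[Li])cc1OCc1ccccc1
F4 | step 12 | dimethyl flavon-3-ylboronate derived from 18 | COc1c(OCc2ccccc2)cc(-c2oc3c(OC)c(OC)c(OC)c(OC)c3c(=O)c2B(OC)OC)cc1OCc1ccccc1
F5 | step 15 | 2-[3,5-bis(benzyloxy)-4-methoxyphenyl]-5-hydroxy-6,7,8-trimethoxy-4H-chromen-4-one | COc1c(OCc2ccccc2)cc(-c2cc(=O)c3c(O)c(OC)c(OC)c(OC)c3o2)cc1OCc1ccccc1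
F6 | step 15 | 5-(benzyloxy)-2-[3,5-bis(benzyloxy)-4-methoxyphenyl]-6,7,8-trimethoxy-4H-chromen-4-one | COc1c(OCc2ccccc2)cc(-c2cc(=O)c3c(OCc4ccccc4)c(OC)c(OC)c(OC)c3o2)cc1OCc1ccccc1
F7 | step 15 | 2,3-epoxide of F6 (racemic) | COc1c(OCc2ccccc2)cc(C23OC2C(=O)c2c(OCc4ccccc4)c(OC)c(OC)c(OC)c2O3)cc1OCc1ccccc1
F8 | step 15 | 5,3',5'-tris(benzyloxy)-3-hydroxy-6,7,8,4'-tetramethoxyflavone | COc1c(OCc2ccccc2)cc(-c2oc3c(OC)c(OC)c(OC)c(OCc4ccccc4)c3c(=O)c2O)cc1OCc1ccccc1
F9 | step 15 | 5,3',5'-tris(benzyloxy)-3,6,7,8,4'-pentamethoxyflavone | COc1c(OCc2ccccc2)cc(-c2oc3c(OC)c(OC)c(OC)c(OCc4ccccc4)c3c(=O)c2OC)cc1OCc1ccccc1
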